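## Retrosynthetic overview

1. The last cuts are the two benzyl groups and the side-chain thioacetal. Before them comes the depside bond between the C1 carboxyl of ring A and O4' of ring B, made by esterifying a ring A acid with a ring B phenol.
2. Ring A is a 2-hydroxy-4-methoxy-6-alkylbenzoate. Carboxyl–C1–C2(OH)–C3 is an acetoacetate skeleton (1,3-dinucleophile). C4(OMe)–C5(H)–C6(CH2R) is an acylketene dimethyl acetal skeleton (1,3-dielectrophile).
3. The key disconnection cuts bonds C3–C4 and C1–C6 of ring A. Both are made in one TiCl4-mediated formal [3+3] cyclocondensation that leaves O2 free and O4 methylated.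
4. The dielectrophile comes from ethyl 3-oxooctanoate: the ketone is stored as a 1,3-dithiane, then ester → acid chloride → C-acylation of 1,1-dimethoxyethene. The dinucleophile comes from methyl acetoacetate by two silylations.
5. Ring A is the only carbocycle built (step 7). Ring B is bought as methyl orsellinate, and its C6' methyl is extended by lateral lithiation and Weinreb acylation.

Key step: step 7

Remark: the diene carries a methyl ester, because an allyl ester would make it an O-allyl silyl ketene acetal open to Ireland–Claisen rearrangement while it is prepared and warmed. The acid is therefore freed later by SN2 demethylation. The target has no stereocentre, and enol ether geometries have no consequence.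

## Route

Step 1
Reactants: 1 ethyl 3-oxooctanoate; 2 propane-1,3-dithiol
Product: 3 ethyl 2-(2-pentyl-1,3-dithian-2-yl)acetate
Conditions: BF3·OEt2 (0.2 equiv), CH2Cl2, 0 °C → rt
Reagents that add atoms: none
Why: Lewis acid catalysed thioacetalization, in which the ketone carbonyl is far more electrophilic than the ester, so only C3 should become the 1,3-dithiane, a mask that later withstands base, TiCl4 and carbodiimide.

Step 2
Reactants: 3 ethyl 2-(2-pentyl-1,3-dithian-2-yl)acetate
Product: 4 2-(2-pentyl-1,3-dithian-2-yl)acetic acid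
Conditions: LiOH, THF/MeOH/H2O, rt; then 1 M HCl, 0 °C
Reagents that add atoms: lithium hydroxide, [Li+].[OH-]
Why: Ester saponification (BAc2), in which the thioacetal is inert to hydroxide, any β-elimination of thiolate from the ester enolate is reversed by intramolecular thia-Michael re-addition, and the carboxylate once formed can no longer eliminate.

Step 3
Reactants: 4 2-(2-pentyl-1,3-dithian-2-yl)acetic acid
Product: 5 2-(2-pentyl-1,3-dithian-2-yl)acetyl chloride
Conditions: (COCl)2 (1.2 equiv), DMF (cat.), CH2Cl2, 0 °C → rt; evaporation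
Reagents that add atoms: oxalyl chloride, O=C(Cl)C(=O)Cl
Why: Acid chloride formation through the Vilsmeier-type chloroiminium species from DMF and oxalyl chloride, which runs at or below room temperature, gives only gaseous by-products and leaves thioethers untouched.

Step 4
Reactants: 5 2-(2-pentyl-1,3-dithian-2-yl)acetyl chloride; 6 1,1-dimethoxyethene
Product: 7 4,4-dimethoxy-1-(2-pentyl-1,3-dithian-2-yl)but-3-en-2-one
Conditions: 6 (2.5 equiv), Et2O, 0 °C → rt; volatiles removed in vacuo, used crude under Ar
Reagents that add atoms: none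
Why: C-acylation of a ketene acetal by addition–elimination, in which the electron-rich CH2 carbon of 6 attacks the acid chloride, the dimethoxycarbenium ion loses its acidic α-proton to give the push–pull alkene, and a second equivalent of 6 consumes the HCl, so no amine (ketene formation, β-elimination of sulfur) is needed and everything except 7 is volatile.

Step 5
Reactants: 8 methyl acetoacetate
Product: 9 methyl 3-(trimethylsilyloxy)but-2-enoate
Conditions: Me3SiCl, Et3N, toluene, rt; filtration, distillation
Reagents that add atoms: chlorotrimethylsilane, C[Si](C)(C)Cl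
Why: O-silylation of the enol form of a β-keto ester under soft enolization should give the silyl enol ether as an E/Z mixture, which does not matter for step 6.

Step 6
Reactants: 9 methyl 3-(trimethylsilyloxy)but-2-enoate
Product: 11 1-methoxy-1,3-bis(trimethylsilyloxy)buta-1,3-diene, via lithium dienolate 10 (not isolated)
Conditions: LiN(iPr)2, THF, −78 °C; Me3SiCl, −78 → 20 °C; hexane, filtration under Ar
Reagents that add atoms: chlorotrimethylsilane, C[Si](C)(C)Cl
Why: Kinetic γ-deprotonation of the vinylogous ester gives the extended dienolate 10, which the hard electrophile Me3SiCl traps on oxygen to give the 1,3-bis(silyloxy)diene, a masked acetoacetate 1,3-dianion with no [3,3] pathway open to it.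

Step 7
Reactants: 7 4,4-dimethoxy-1-(2-pentyl-1,3-dithian-2-yl)but-3-en-2-one; 11 1-methoxy-1,3-bis(trimethylsilyloxy)buta-1,3-diene
Product: 13 methyl 2-hydroxy-4-methoxy-6-[(2-pentyl-1,3-dithian-2-yl)methyl]benzoate, via open-chain vinylogous ester 12 (not isolated)
Conditions: TiCl4 (1.1 equiv), CH2Cl2, 4 Å MS, −78 → 20 °C; then ice-water
Reagents that add atoms: none
Why: TiCl4 binds the ketone oxygen of 7 (a six-membered O,S-chelate with one dithiane sulfur is possible) and turns the push–pull enone into a titanium enolate/dimethoxycarbenium ion with its positive charge on the acetal carbon; the terminal CH2 of 11, the most nucleophilic diene carbon, adds there in Mukaiyama–Michael fashion, and loss of one methoxide gives 12 (bond C3–C4). The remaining enolate carbon between the two carbonyl groups of the acetoacetate part then attacks the regenerated, titanium-activated ketone in an intramolecular Mukaiyama aldol reaction (bond C1–C6); this is a favoured 6-(enolexo)-exo-trig closure that needs C3 and C6 cis on the C4=C5 bond, a geometry easily reached because rotation about a Lewis acid complexed push–pull double bond is facile. Elimination of the tertiary titanium alkoxide and enolization of the C2 carbonyl are driven by aromatization and should deliver ring A with O2 free (hydrogen-bonded to the ester) and O4 methylated. The closest known reaction type is the Lewis acid mediated formal [3+3] cyclocondensation of 1,3-bis(silyloxy)-1,3-dienes with 3-alkoxy and 3,3-dialkoxy enones to 4-alkoxysalicylates. No stereocentre is created; the selectivity needed is regiochemical (diene terminus to C(OMe)2 and not to C=O, which would lead to the 4-alkyl-6-methoxy isomer), and it is secured by the two oxygen donors that localize the cation on the acetal carbon, by the neopentyl-like shielding of the ketone by the CH2–dithiane group and by the low starting temperature. A thioacetal masks the side-chain ketone because, unlike an O,O-ketal, it does not ionize with TiCl4 to a competing oxocarbenium electrophile.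

Step 8
Reactants: 13 methyl 2-hydroxy-4-methoxy-6-[(2-pentyl-1,3-dithian-2-yl)methyl]benzoate
Product: 14 methyl 2-(benzyloxy)-4-methoxy-6-[(2-pentyl-1,3-dithian-2-yl)methyl]benzoate
Conditions: BnBr (1.2 equiv), K2CO3, DMF, 60 °C
Reagents that add atoms: benzyl bromide, BrCc1ccccc1
Why: Williamson etherification, in which K2CO3 in DMF breaks the hydrogen bond of the salicylate OH and the phenoxide outcompetes the hindered, weakly nucleophilic dithiane sulfur for the halide.

Step 9
Reactants: 14 methyl 2-(benzyloxy)-4-methoxy-6-[(2-pentyl-1,3-dithian-2-yl)methyl]benzoate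
Product: 15 2-(benzyloxy)-4-methoxy-6-[(2-pentyl-1,3-dithian-2-yl)methyl]benzoic acid
Conditions: n-PrSLi, HMPA, rt; then cold 1 M HCl
Reagents that add atoms: none
Why: SN2 dealkylation of a hindered methyl ester by a soft thiolate (BAl2), which attacks the open methyl carbon instead of the shielded carbonyl; carboxylate leaves far more readily than aryloxide, so both aryl ethers persist at rt, and the weakly basic medium spares the benzylic CH2 next to the dithiane.

Step 10
Reactants: 16 hexanoyl chloride; 17 N,O-dimethylhydroxylamine hydrochloride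
Product: 18 N-methoxy-N-methylhexanamide
Conditions: Et3N (2.2 equiv), CH2Cl2, 0 °C → rt
Reagents that add atoms: none
Why: Simple N-acylation of the liberated hydroxylamine by an acid chloride (Weinreb amide formation).

Step 11
Reactants: 19 methyl 2,4-dihydroxy-6-methylbenzoate
Product: 20 methyl 4-(benzyloxy)-2-hydroxy-6-methylbenzoate
Conditions: BnBr (1.0 equiv), K2CO3, acetone, reflux
Reagents that add atoms: benzyl bromide, BrCc1ccccc1
Why: Regioselective Williamson etherification, since the 4-OH is free and more acidic while the 2-OH is tied up in a hydrogen bond to the ester carbonyl and flanked by it.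

Step 12
Reactants: 20 methyl 4-(benzyloxy)-2-hydroxy-6-methylbenzoate
Product: 21 methyl 4-(benzyloxy)-2-methoxy-6-methylbenzoate
Conditions: MeI, K2CO3, DMF, 40 °C
Reagents that add atoms: iodomethane, CI
Why: Williamson methylation of the only remaining phenol in a dipolar aprotic solvent, which sets the 2'-methoxy group of ring B.

Step 13
Reactants: 21 methyl 4-(benzyloxy)-2-methoxy-6-methylbenzoate; 18 N-methoxy-N-methylhexanamide
Product: 23 methyl 4-(benzyloxy)-2-methoxy-6-(2-oxoheptyl)benzoate, via benzylic lithium species 22 (not isolated)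
Conditions: LiN(iPr)2, THF, −78 °C; then 18, −78 °C; AcOH quench at −78 °C
Reagents that add atoms: none
Why: Lateral lithiation of an ortho-toluate followed by Weinreb ketone synthesis, in which the chelated tetrahedral adduct survives until the cold acidic quench, so over-addition and enolate-driven lactonization are avoided, and the 2,6-disubstituted ester is too hindered for self-condensation.

Step 14
Reactants: 23 methyl 4-(benzyloxy)-2-methoxy-6-(2-oxoheptyl)benzoate
Product: 24 4-(benzyloxy)-2-methoxy-6-(2-oxoheptyl)benzoic acid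
Conditions: KOH, EtOH/H2O, reflux; then cold 1 M HCl
Reagents that add atoms: potassium hydroxide, [K+].[OH-]
Why: Saponification of the hindered ester is assisted by the neighbouring ketone enolate (a transient enol lactone that hydroxide opens), and the keto carboxylate is stable in aqueous base.

Step 15
Reactants: 24 4-(benzyloxy)-2-methoxy-6-(2-oxoheptyl)benzoic acid
Product: 25 4-hydroxy-2-methoxy-6-(2-oxoheptyl)benzoic acid
Conditions: H2 (1 atm), Pd/C (10 wt%), EtOAc, rt
Reagents that add atoms: none
Why: Catalytic hydrogenolysis of an aryl benzyl ether, to which the non-benzylic aliphatic ketone, the arene and the acid are inert at atmospheric pressure.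

Step 16
Reactants: 25 4-hydroxy-2-methoxy-6-(2-oxoheptyl)benzoic acid
Product: 26 benzyl 4-hydroxy-2-methoxy-6-(2-oxoheptyl)benzoate
Conditions: BnBr (1.05 equiv), KHCO3, DMF, rt
Reagents that add atoms: benzyl bromide, BrCc1ccccc1
Why: Chemoselective carboxylate O-alkylation (SN2), because KHCO3 ionizes only the carboxylic acid and leaves the phenol protonated and unreactive.

Step 17
Reactants: 15 2-(benzyloxy)-4-methoxy-6-[(2-pentyl-1,3-dithian-2-yl)methyl]benzoic acid; 26 benzyl 4-hydroxy-2-methoxy-6-(2-oxoheptyl)benzoate
Product: 27 benzyl 4-({2-(benzyloxy)-4-methoxy-6-[(2-pentyl-1,3-dithian-2-yl)methyl]benzoyl}oxy)-2-methoxy-6-(2-oxoheptyl)benzoate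
Conditions: DCC, DMAP, CH2Cl2, 0 °C → rt
Reagents that add atoms: none
Why: Steglich esterification, in which the acylpyridinium ion from 15 meets the only free hydroxyl of 26, the thioacetal blocks enol lactonization of the activated acid, and the 2-O-benzyl group blocks self-acylation.

Step 18
Reactants: 27 benzyl 4-({2-(benzyloxy)-4-methoxy-6-[(2-pentyl-1,3-dithian-2-yl)methyl]benzoyl}oxy)-2-methoxy-6-(2-oxoheptyl)benzoate
Product: 28 benzyl 4-{[2-(benzyloxy)-4-methoxy-6-(2-oxoheptyl)benzoyl]oxy}-2-methoxy-6-(2-oxoheptyl)benzoate
Conditions: PhI(OCOCF3)2 (1.5 equiv), MeCN/H2O, 0 °C → rt, short contact; aq NaHCO3 work-up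
Reagents that add atoms: water, O
Why: Oxidative dethioacetalization by trivalent iodine, in which sulfur, the most oxidizable site now that every phenol is masked, is activated, the ring opens to a thionium ion, water adds, and the hemithioacetal collapses to the ketone.

Step 19
Reactants: 28 benzyl 4-{[2-(benzyloxy)-4-methoxy-6-(2-oxoheptyl)benzoyl]oxy}-2-methoxy-6-(2-oxoheptyl)benzoate
Product: 29 4-{[2-hydroxy-4-methoxy-6-(2-oxoheptyl)benzoyl]oxy}-2-methoxy-6-(2-oxoheptyl)benzoic acid (CNP0177576.0)
Conditions: H2 (1 atm), Pd/C (10 wt%), EtOAc, rt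
Reagents that add atoms: none
Why: Catalytic hydrogenolysis removes the benzyl ether and the benzyl ester together under neutral conditions once all sulfur is gone, and the depside aryl ester and both aliphatic ketones are not touched.

## Compound list

1 | ethyl 3-oxooctanoate | CCCCCC(=O)CC(=O)OCC | starting material
2 | propane-1,3-dithiol | SCCCS | starting material
3 | ethyl 2-(2-pentyl-1,3-dithian-2-yl)acetate | CCCCCC1(CC(=O)OCC)SCCCS1 | intermediate
4 | 2-(2-pentyl-1,3-dithian-2-yl)acetic acid | CCCCCC1(CC(=O)O)SCCCS1 | intermediate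
5 | 2-(2-pentyl-1,3-dithian-2-yl)acetyl chloride | CCCCCC1(CC(=O)Cl)SCCCS1 | intermediate
6 | 1,1-dimethoxyethene | C=C(OC)OC | starting material
7 | 4,4-dimethoxy-1-(2-pentyl-1,3-dithian-2-yl)but-3-en-2-one | COC(OC)=CC(=O)CC1(CCCCC)SCCCS1 | intermediate
8 | methyl acetoacetate | CC(=O)CC(=O)OC | starting material
9 | methyl 3-(trimethylsilyloxy)but-2-enoate (E/Z mixture) | COC(=O)C=C(C)O[Si](C)(C)C | intermediate
10 | lithium dienolate of 9 | COC(O[Li])=CC(=C)O[Si](C)(C)C | intermediate (not isolated)
11 | 1-methoxy-1,3-bis(trimethylsilyloxy)buta-1,3-diene | COC(=CC(=C)O[Si](C)(C)C)O[Si](C)(C)C | intermediate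
12 | methyl 5-methoxy-3,7-dioxo-8-(2-pentyl-1,3-dithian-2-yl)oct-5-enoate (drawn metal-free, present as its titanium/silyl enolate) | COC(=O)CC(=O)CC(OC)=CC(=O)CC1(CCCCC)SCCCS1 | intermediate (not isolated)
13 | methyl 2-hydroxy-4-methoxy-6-[(2-pentyl-1,3-dithian-2-yl)methyl]benzoate | COC(=O)c1c(O)cc(OC)cc1CC1(CCCCC)SCCCS1 | intermediate
14 | methyl 2-(benzyloxy)-4-methoxy-6-[(2-pentyl-1,3-dithian-2-yl)methyl]benzoate | COC(=O)c1c(OCc2ccccc2)cc(OC)cc1CC1(CCCCC)SCCCS1 | intermediate
15 | 2-(benzyloxy)-4-methoxy-6-[(2-pentyl-1,3-dithian-2-yl)methyl]benzoic acid | OC(=O)c1c(OCc2ccccc2)cc(OC)cc1CC1(CCCCC)SCCCS1 | intermediate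
16 | hexanoyl chloride | CCCCCC(=O)Cl | starting material
17 | N,O-dimethylhydroxylamine hydrochloride | CNOC.Cl | starting material
18 | N-methoxy-N-methylhexanamide | CCCCCC(=O)N(C)OC | intermediate
19 | methyl 2,4-dihydroxy-6-methylbenzoate (methyl orsellinate) | COC(=O)c1c(C)cc(O)cc1O | starting material
20 | methyl 4-(benzyloxy)-2-hydroxy-6-methylbenzoate | COC(=O)c1c(C)cc(OCc2ccccc2)cc1O | intermediate
21 | methyl 4-(benzyloxy)-2-methoxy-6-methylbenzoate | COC(=O)c1c(C)cc(OCc2ccccc2)cc1OC | intermediate
22 | benzylic lithium species of 21 | [Li]Cc1cc(OCc2ccccc2)cc(OC)c1C(=O)OC | intermediate (not isolated)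
23 | methyl 4-(benzyloxy)-2-methoxy-6-(2-oxoheptyl)benzoate | CCCCCC(=O)Cc1cc(OCc2ccccc2)cc(OC)c1C(=O)OC | intermediate
24 | 4-(benzyloxy)-2-methoxy-6-(2-oxoheptyl)benzoic acid | CCCCCC(=O)Cc1cc(OCc2ccccc2)cc(OC)c1C(=O)O | intermediate
25 | 4-hydroxy-2-methoxy-6-(2-oxoheptyl)benzoic acid | CCCCCC(=O)Cc1cc(O)cc(OC)c1C(=O)O | intermediate
26 | benzyl 4-hydroxy-2-methoxy-6-(2-oxoheptyl)benzoate | CCCCCC(=O)Cc1cc(O)cc(OC)c1C(=O)OCc1ccccc1 | intermediate
27 | benzyl 4-({2-(benzyloxy)-4-methoxy-6-[(2-pentyl-1,3-dithian-2-yl)methyl]benzoyl}oxy)-2-methoxy-6-(2-oxoheptyl)benzoate | CCCCCC(=O)Cc1cc(OC(=O)c2c(OCc3ccccc3)cc(OC)cc2CC2(CCCCC)SCCCS2)cc(OC)c1C(=O)OCc1ccccc1 | intermediate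
28 | benzyl 4-{[2-(benzyloxy)-4-methoxy-6-(2-oxoheptyl)benzoyl]oxy}-2-methoxy-6-(2-oxoheptyl)benzoate | CCCCCC(=O)Cc1cc(OC)cc(OCc2ccccc2)c1C(=O)Oc1cc(CC(=O)CCCCC)c(C(=O)OCc2ccccc2)c(OC)c1 | intermediate
29 | 4-{[2-hydroxy-4-methoxy-6-(2-oxoheptyl)benzoyl]oxy}-2-methoxy-6-(2-oxoheptyl)benzoic acid | CCCCCC(=O)Cc1cc(OC)cc(O)c1C(=O)Oc1cc(CC(=O)CCCCC)c(C(=O)O)c(OC)c1 | target

## Totals

Total step count: 19.
Longest linear sequence: 10 steps (1, 2, 3, 4, 7, 8, 9, 17, 18, 19).

## Steps most likely to fail

**1. Step 7.**
- Risks: leakage of the diene terminus to 1,2-attack on the ketone; ring closure through oxygen instead of carbon; TiCl4-promoted enolization of the ketone with β-elimination of sulfur and opening of the thioacetal; hydrolysis of either moisture-sensitive partner before they meet.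
- Fallback (ring A taken from the aromatic pool, side chain added by toluate chemistry): it sets out from 19. The free 4-hydroxyl is methylated selectively (MeI, one equivalent, K2CO3, acetone) to methyl 2-hydroxy-4-methoxy-6-methylbenzoate F1. The chelated 2-hydroxyl is benzylated (BnBr, K2CO3, DMF) to methyl 2-(benzyloxy)-4-methoxy-6-methylbenzoate F2. Lateral lithiation with LiN(iPr)2 and acylation with 18 gives methyl 2-(benzyloxy)-4-methoxy-6-(2-oxoheptyl)benzoate F3. Brief thioacetalization with 2 (BF3·OEt2 cat., CH2Cl2, 0 °C) comes back to the route at 14.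

**2. Step 4.**
- Risks: chloride-induced demethylation of the dimethoxycarbenium intermediate before it loses its proton (collapse to the β-keto ester level); dehydrochlorination of the acid chloride to a ketene followed by [2+2] addition; hydrolysis of the ketene acetal function on handling.
- Fallback (the two-carbon unit enters as an acetylide nucleophile): it sets out from 4. Coupling with 17 (1,1'-carbonyldiimidazole, CH2Cl2) gives N-methoxy-N-methyl-2-(2-pentyl-1,3-dithian-2-yl)acetamide F4. Lithium methoxyacetylide F5 is generated in THF from 2-chloro-1,1-dimethoxyethane and LiNEt2 (three equivalents). It adds to F4 at low temperature to give 4-methoxy-1-(2-pentyl-1,3-dithian-2-yl)but-3-yn-2-one F6. Base-catalysed conjugate addition of methanol (DMAP cat., 0 °C) to the alkoxy-bearing alkyne carbon comes back to the route at 7.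

**3. Step 18.**
- Risks: oxidation of the electron-rich dialkoxyarene by the iodine reagent; stalling at a partly hydrolysed sulfur intermediate; acid-promoted enol lactonization of the freed ring A ketone onto the depside carbonyl, with expulsion of the ring B phenol.
- Fallback (the mask is exchanged before the fragile depside exists): it sets out from 14. Treatment with PhI(OCOCF3)2 in MeCN containing ethane-1,2-diol converts the dithiane directly into the ketal, methyl 2-(benzyloxy)-4-methoxy-6-[(2-pentyl-1,3-dioxolan-2-yl)methyl]benzoate F7. Thiolate demethylation (n-PrSLi, HMPA) gives 2-(benzyloxy)-4-methoxy-6-[(2-pentyl-1,3-dioxolan-2-yl)methyl]benzoic acid F8. Steglich esterification with 26 gives benzyl 4-({2-(benzyloxy)-4-methoxy-6-[(2-pentyl-1,3-dioxolan-2-yl)methyl]benzoyl}oxy)-2-methoxy-6-(2-oxoheptyl)benzoate F9. Mild non-oxidative hydrolysis (pyridinium tosylate, wet acetone) comes back to the route at 28.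

## Further compounds

F1 | step 7 | methyl 2-hydroxy-4-methoxy-6-methylbenzoate | COC(=O)c1c(C)cc(OC)cc1O
F2 | step 7 | methyl 2-(benzyloxy)-4-methoxy-6-methylbenzoate | COC(=O)c1c(C)cc(OC)cc1OCc1ccccc1
F3 | step 7 | methyl 2-(benzyloxy)-4-methoxy-6-(2-oxoheptyl)benzoate | CCCCCC(=O)Cc1cc(OC)cc(OCc2ccccc2)c1C(=O)OC
F4 | step 4 | N-methoxy-N-methyl-2-(2-pentyl-1,3-dithian-2-yl)acetamide | CCCCCC1(CC(=O)N(C)OC)SCCCS1
F5 | step 4 | lithium methoxyacetylide | [Li]C#COC
F6 | step 4 | 4-methoxy-1-(2-pentyl-1,3-dithian-2-yl)but-3-yn-2-one | COC#CC(=O)CC1(CCCCC)SCCCS1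
F7 | step 18 | methyl 2-(benzyloxy)-4-methoxy-6-[(2-pentyl-1,3-dioxolan-2-yl)methyl]benzoate | COC(=O)c1c(OCc2ccccc2)cc(OC)cc1CC1(CCCCC)OCCO1
F8 | step 18 | 2-(benzyloxy)-4-methoxy-6-[(2-pentyl-1,3-dioxolan-2-yl)methyl]benzoic acid | OC(=O)c1c(OCc2ccccc2)cc(OC)cc1CC1(CCCCC)OCCO1
F9 | step 18 | benzyl 4-({2-(benzyloxy)-4-methoxy-6-[(2-pentyl-1,3-dioxolan-2-yl)methyl]benzoyl}oxy)-2-methoxy-6-(2-oxoheptyl)benzoate | CCCCCC(=O)Cc1cc(OC(=O)c2c(OCc3ccccc3)cc(OC)cc2CC2(CCCCC)OCCO2)cc(OC)c1C(=O)OCc1ccccc1
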